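**Plan**

- The target is (3Z,5S,6S,7R,9E,12S,13R)-configured, and its single ring is the oxocene O1/C7–C13. Retrosynthesis cuts C3=C4 (enyne cross-metathesis), C5–C6 (chloroallylboration of a C6 aldehyde), C12–Br (from C12–OH with inversion) and then the ring bond C7–C8.
- The ring cut is possible because C7 bears the ring oxygen and is α to C6, which can be carried as a carboxamide, while C8 is allylic to the C9=C10 chloroalkene. An α-alkoxy amide enolate at C7 can therefore displace an allylic chloride at C8.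
- The acyclic precursor is cut further at O–C7 (ether formation), C8–C9 (carbonylation), C9–C10 (alkyne homologation) and C12–C13 (alkoxyallylboration of propanal).
- Forward: C10–C15 is made from propanal and allyl MOM ether, the glycolamide ether adds C6–C7, and the vinyl group is taken to alkyne, chloroiodoalkene, enoate and allylic chloride. The oxocene then closes in step 10, followed by C12 bromide, C6 aldehyde, the C4–C5 unit and the C1–C3 enyne.
- Stereochemistry: C12/C13 come from a reagent-controlled (Z)-alkoxyallylboration; C7 from substrate control by C13 in the ring closure; C12 is inverted on bromination; C5/C6 come from a reagent-controlled (Z)-chloroallylboration; the ring alkene geometry from anti addition of ICl; the C3=C4 Z geometry from kinetic cross-metathesis.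

Key step: step 10

Remark on the chemistry: atoms are numbered C1 (alkyne terminus) to C15 (ethyl terminus); the ring alkene with C8 and C11 cis is E by the sequence rules because chlorine outranks C11; the facial sense assigned to both diisopinocampheylborane reagents is taken from their established aldehyde-face preference.

**Route**

Step 1
Reactants: 1 propanal; 2 allyl methoxymethyl ether
Product: 4 (3R,4R)-4-(methoxymethoxy)hex-5-en-3-ol, via (Z)-γ-(methoxymethoxy)allyl-diisopinocampheylborane 3 (not isolated)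
Conditions: 2, sec-BuLi, THF, −78 °C; (−)-Ipc2BOMe [from (+)-α-pinene]; BF3·OEt2; 1, −78 °C → rt; NaOH, H2O2
Reagents that add atoms: allyl methoxymethyl ether 2, C=CCOCOC
Why: Brown (Z)-γ-alkoxyallylboration, in which the chair Zimmerman–Traxler transition state converts the Z geometry of the allylborane into the syn C12/C13 relationship and the isopinocampheyl groups from (+)-α-pinene direct the allyl unit to the Si face of propanal, setting (12R,13R).

Step 2
Reactants: 4 (3R,4R)-4-(methoxymethoxy)hex-5-en-3-ol; 5 2-bromo-N,N-dimethylacetamide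
Product: 7 2-{[(3R,4R)-4-(methoxymethoxy)hex-5-en-3-yl]oxy}-N,N-dimethylacetamide, via sodium (3R,4R)-4-(methoxymethoxy)hex-5-en-3-olate 6 (not isolated)
Conditions: NaH, THF–DMF, 0 °C; 5, 0 °C → rt
Reagents that add atoms: 2-bromo-N,N-dimethylacetamide 5, CN(C)C(=O)CBr
Why: Williamson etherification of the sodium alkoxide with the primary α-bromo amide is a fast SN2 reaction that installs C6 and C7 as the glycolamide without touching either stereocentre.

Step 3
Reactants: 7 2-{[(3R,4R)-4-(methoxymethoxy)hex-5-en-3-yl]oxy}-N,N-dimethylacetamide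
Product: 9 2-{[(3R,4R)-6-hydroxy-4-(methoxymethoxy)hexan-3-yl]oxy}-N,N-dimethylacetamide, via B-alkyl-9-borabicyclo[3.3.1]nonane adduct 8 (not isolated)
Conditions: 9-BBN-H, THF, 0 °C → rt; NaOH, H2O2, 0 °C
Reagents that add atoms: hydrogen peroxide, OO
Why: Anti-Markovnikov hydroboration–oxidation of the monosubstituted alkene with the bulky borane places boron on the terminal carbon far faster than this borane attacks a tertiary amide at room temperature, and no stereocentre is formed.

Step 4
Reactants: 9 2-{[(3R,4R)-6-hydroxy-4-(methoxymethoxy)hexan-3-yl]oxy}-N,N-dimethylacetamide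
Product: 10 2-{[(3R,4R)-4-(methoxymethoxy)-6-oxohexan-3-yl]oxy}-N,N-dimethylacetamide
Conditions: Dess–Martin periodinane, CH2Cl2, 0 °C → rt
Reagents that add atoms: none
Why: Dess–Martin oxidation stops at the aldehyde under near-neutral conditions that spare the MOM acetal and should not promote β-elimination of the C12 alkoxy group.

Step 5
Reactants: 10 2-{[(3R,4R)-4-(methoxymethoxy)-6-oxohexan-3-yl]oxy}-N,N-dimethylacetamide; 11 dimethyl (1-diazo-2-oxopropyl)phosphonate
Product: 12 2-{[(3R,4R)-4-(methoxymethoxy)hept-6-yn-3-yl]oxy}-N,N-dimethylacetamide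
Conditions: 11, K2CO3, MeOH, 0 °C → rt
Reagents that add atoms: dimethyl (1-diazo-2-oxopropyl)phosphonate 11, COP(=O)(OC)C(=[N+]=[N-])C(C)=O
Why: Ohira–Bestmann variant of the Seyferth–Gilbert homologation, in which the diazomethylphosphonate anion released by methanolysis converts the aldehyde into the terminal alkyne (new carbon C9) under mild carbonate conditions.

Step 6
Reactants: 12 2-{[(3R,4R)-4-(methoxymethoxy)hept-6-yn-3-yl]oxy}-N,N-dimethylacetamide; 13 iodine monochloride
Product: 14 2-{[(3R,4R,6E)-6-chloro-7-iodo-4-(methoxymethoxy)hept-6-en-3-yl]oxy}-N,N-dimethylacetamide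
Conditions: ICl, CH2Cl2, −78 → 0 °C, dark
Reagents that add atoms: iodine monochloride 13, ClI
Why: Electrophilic iodochlorination of a terminal alkyne, in which the iodonium ion is opened by chloride at the internal carbon in anti fashion, giving the (E)-2-chloro-1-iodoalkene with C11 and iodine cis and so fixing the later ring-cis geometry of C9=C10.

Step 7
Reactants: 14 2-{[(3R,4R,6E)-6-chloro-7-iodo-4-(methoxymethoxy)hept-6-en-3-yl]oxy}-N,N-dimethylacetamide; 15 carbon monoxide
Product: 16 methyl (2E,5R,6R)-3-chloro-6-[2-(dimethylamino)-2-oxoethoxy]-5-(methoxymethoxy)oct-2-enoate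
Conditions: Pd(PPh3)4 (5 mol%), CO (1 atm), Et3N, MeOH–DMF, 50 °C
Reagents that add atoms: carbon monoxide 15, [C-]#[O+]; methanol, CO
Why: Palladium-catalysed alkoxycarbonylation, in which zerovalent palladium inserts into the vinyl C–I bond much faster than into the vinyl C–Cl bond and CO insertion followed by methanolysis delivers the enoate (new carbon C8) with retention of alkene geometry.

Step 8
Reactants: 16 methyl (2E,5R,6R)-3-chloro-6-[2-(dimethylamino)-2-oxoethoxy]-5-(methoxymethoxy)oct-2-enoate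
Product: 17 2-{[(3R,4R,6E)-6-chloro-8-hydroxy-4-(methoxymethoxy)oct-6-en-3-yl]oxy}-N,N-dimethylacetamide
Conditions: LiBH4, THF, 0 °C
Reagents that add atoms: none
Why: Chemoselective borohydride reduction, since LiBH4 reduces esters but leaves tertiary amides untouched at 0 °C and 1,2-hydride delivery to the β-chloro enoate should give the allylic alcohol with the alkene geometry intact.

Step 9
Reactants: 17 2-{[(3R,4R,6E)-6-chloro-8-hydroxy-4-(methoxymethoxy)oct-6-en-3-yl]oxy}-N,N-dimethylacetamide
Product: 19 2-{[(3R,4R,6E)-6,8-dichloro-4-(methoxymethoxy)oct-6-en-3-yl]oxy}-N,N-dimethylacetamide, via allylic methanesulfonate 18 (not isolated)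
Conditions: MsCl, Et3N, CH2Cl2, 0 °C; LiCl, THF, rt
Reagents that add atoms: lithium chloride, [Li+].[Cl-]; methanesulfonyl chloride, CS(=O)(=O)Cl (retained only in 18)
Why: Mesylation followed by SN2 displacement with chloride at the unhindered primary allylic carbon gives the allylic chloride without allylic transposition, because the SN2' terminus C10 is fully substituted.

Step 10
Reactants: 19 2-{[(3R,4R,6E)-6,8-dichloro-4-(methoxymethoxy)oct-6-en-3-yl]oxy}-N,N-dimethylacetamide
Product: 21 (2R,4E,7R,8R)-5-chloro-8-ethyl-7-(methoxymethoxy)-N,N-dimethyl-3,6,7,8-tetrahydro-2H-oxocine-2-carboxamide, via potassium (Z)-amide enolate 20 (not isolated)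
Conditions: KN(SiMe3)2, THF (0.01 M), −78 °C
Reagents that add atoms: none
Why: KN(SiMe3)2 deprotonates C7 to give the potassium (Z)-amide enolate 20, whose α-carbon displaces the primary allylic chloride at C8 in an intramolecular SN2 reaction that forms the C7–C8 bond. The closest known reaction type is the intramolecular amide enolate alkylation used to make cis-2,8-disubstituted oxocenes. The oxocene closes in an 8-exo-tet mode with the enolate double bond exocyclic to the new ring. The new stereocentre C7 is controlled by C13: in the reactive conformer the C13–H bond eclipses the enolate plane to avoid allylic strain, so the C12 tether and the ethyl group sit on opposite faces and the tethered electrophile reaches C7 from its own face, which leaves the carboxamide cis to the ethyl group (7R). The step needs C- over O-alkylation, SN2 over SN2' attack and cyclisation over oligomerisation; the soft enolate carbon, the fully substituted chlorine-bearing C10, the ring-cis alkene that holds C8 near C7 and high dilution at −78 °C should secure these, while the vinyl chloride is inert to the base.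

Step 11
Reactants: 21 (2R,4E,7R,8R)-5-chloro-8-ethyl-7-(methoxymethoxy)-N,N-dimethyl-3,6,7,8-tetrahydro-2H-oxocine-2-carboxamide
Product: 22 (2R,4E,7R,8R)-5-chloro-8-ethyl-7-hydroxy-N,N-dimethyl-3,6,7,8-tetrahydro-2H-oxocine-2-carboxamide
Conditions: conc. HCl, MeOH, rt → 40 °C
Reagents that add atoms: none
Why: Acid-catalysed acetal exchange with methanol removes the MOM group as dimethoxymethane, and the tertiary amide, the vinyl chloride and the three stereocentres should be inert to these conditions.

Step 12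
Reactants: 22 (2R,4E,7R,8R)-5-chloro-8-ethyl-7-hydroxy-N,N-dimethyl-3,6,7,8-tetrahydro-2H-oxocine-2-carboxamide; 23 carbon tetrabromide
Product: 24 (2R,4E,7S,8R)-7-bromo-5-chloro-8-ethyl-N,N-dimethyl-3,6,7,8-tetrahydro-2H-oxocine-2-carboxamide
Conditions: CBr4, P(n-C8H17)3, toluene, 70 °C
Reagents that add atoms: carbon tetrabromide 23, BrC(Br)(Br)Br
Why: Appel-type bromination, in which the alkoxyphosphonium ion formed at O12 is displaced by bromide with SN2 inversion to turn (12R)-OH into (12S)-Br, a conversion established for oxocene alcohols next to the ring-oxygen-bearing carbon, and the carboxamide lies on the face of the leaving group so it cannot participate.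

Step 13
Reactants: 24 (2R,4E,7S,8R)-7-bromo-5-chloro-8-ethyl-N,N-dimethyl-3,6,7,8-tetrahydro-2H-oxocine-2-carboxamide
Product: 25 (2R,4E,7S,8R)-7-bromo-5-chloro-8-ethyl-3,6,7,8-tetrahydro-2H-oxocine-2-carbaldehyde
Conditions: Cp2Zr(H)Cl, THF, rt, short reaction time; aqueous work-up; used crude
Reagents that add atoms: none
Why: Reduction of a tertiary amide with the Schwartz reagent gives a zirconated hemiaminal that releases the aldehyde only on work-up, so over-reduction and epimerisation at C7 should be avoided and the trisubstituted chloroalkene and the alkyl bromide are left alone.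

Step 14
Reactants: 25 (2R,4E,7S,8R)-7-bromo-5-chloro-8-ethyl-3,6,7,8-tetrahydro-2H-oxocine-2-carbaldehyde; 26 allyl chloride
Product: 28 (1S,2S)-1-[(2R,4E,7S,8R)-7-bromo-5-chloro-8-ethyl-3,6,7,8-tetrahydro-2H-oxocin-2-yl]-2-chlorobut-3-en-1-ol, via (Z)-γ-chloroallyl-diisopinocampheylborane 27 (not isolated)
Conditions: 26, (+)-Ipc2BOMe [from (−)-α-pinene], LiN(c-C6H11)2, Et2O, −95 °C; BF3·OEt2; 25, −95 °C; pH 7 buffer, H2O2, 0 °C
Reagents that add atoms: allyl chloride 26, C=CCCl
Why: Brown-type (Z)-γ-chloroallylboration, in which the Z reagent reacts through a chair Zimmerman–Traxler transition state to give the syn chlorohydrin and the isopinocampheyl groups from (−)-α-pinene direct addition to the Re face of the aldehyde, setting (5S,6S) under reagent control against the modest Felkin preference of the α-alkoxy aldehyde.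

Step 15
Reactants: 29 (triisopropylsilyl)acetylene; 30 vinyl bromide
Product: 31 triisopropyl(but-3-en-1-yn-1-yl)silane
Conditions: PdCl2(PPh3)2 (2 mol%), CuI (4 mol%), Et2NH, THF, rt
Reagents that add atoms: vinyl bromide 30, C=CBr
Why: Sonogashira coupling of a terminal alkyne with vinyl bromide is a standard route to silyl-capped conjugated enynes.

Step 16
Reactants: 28 (1S,2S)-1-[(2R,4E,7S,8R)-7-bromo-5-chloro-8-ethyl-3,6,7,8-tetrahydro-2H-oxocin-2-yl]-2-chlorobut-3-en-1-ol; 31 triisopropyl(but-3-en-1-yn-1-yl)silane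
Product: 32 (1S,2S,3Z)-1-[(2R,4E,7S,8R)-7-bromo-5-chloro-8-ethyl-3,6,7,8-tetrahydro-2H-oxocin-2-yl]-2-chloro-6-(triisopropylsilyl)hex-3-en-5-yn-1-ol
Conditions: second-generation Grubbs catalyst (H2IMes)(PCy3)Cl2Ru=CHPh (10 mol%), 31 (excess), CH2Cl2, 40 °C
Reagents that add atoms: triisopropyl(but-3-en-1-yn-1-yl)silane 31, C=CC#C[Si](C(C)C)(C(C)C)C(C)C
Why: Olefin cross-metathesis of a terminal alkene with a conjugated enyne is kinetically Z-selective because the slim alkynyl group is tolerated cis in the metallacyclobutane and the enyne product does not re-enter the cycle, while the bulky silyl cap keeps the alkyne out of enyne metathesis and the trisubstituted vinyl chloride is unreactive.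

Step 17
Reactants: 32 (1S,2S,3Z)-1-[(2R,4E,7S,8R)-7-bromo-5-chloro-8-ethyl-3,6,7,8-tetrahydro-2H-oxocin-2-yl]-2-chloro-6-(triisopropylsilyl)hex-3-en-5-yn-1-ol
Product: 33 (1S,2S,3Z)-1-[(2R,4E,7S,8R)-7-bromo-5-chloro-8-ethyl-3,6,7,8-tetrahydro-2H-oxocin-2-yl]-2-chlorohex-3-en-5-yn-1-ol
Conditions: Bu4NF, AcOH (1:1), THF, 0 °C → rt
Reagents that add atoms: none
Why: Fluoride-induced protodesilylation of the alkynylsilane, with acetic acid buffering so that the medium should not become basic enough to close the chlorohydrin to an epoxide or to eliminate HBr.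

**Compound list**

1 | propanal | CCC=O | starting material
2 | allyl methoxymethyl ether | C=CCOCOC | starting material
3 | (Z)-γ-(methoxymethoxy)allyl-diisopinocampheylborane [Ipc from (+)-α-pinene] | COCO/C=C\CB([C@@H]1C[C@@H]2C[C@H]([C@H]1C)C2(C)C)[C@@H]1C[C@@H]2C[C@H]([C@H]1C)C2(C)C | intermediate (not isolated)
4 | (3R,4R)-4-(methoxymethoxy)hex-5-en-3-ol | CC[C@@H](O)[C@H](OCOC)C=C | intermediate
5 | 2-bromo-N,N-dimethylacetamide | CN(C)C(=O)CBr | starting material
6 | sodium (3R,4R)-4-(methoxymethoxy)hex-5-en-3-olate | CC[C@@H]([O-])[C@H](OCOC)C=C.[Na+] | intermediate (not isolated)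
7 | 2-{[(3R,4R)-4-(methoxymethoxy)hex-5-en-3-yl]oxy}-N,N-dimethylacetamide | CN(C)C(=O)CO[C@H](CC)[C@H](OCOC)C=C | intermediate
8 | B-alkyl-9-borabicyclo[3.3.1]nonane adduct of 7 (boron on the terminal carbon) | CN(C)C(=O)CO[C@H](CC)[C@H](OCOC)CCB1C2CCCC1CCC2 | intermediate (not isolated)
9 | 2-{[(3R,4R)-6-hydroxy-4-(methoxymethoxy)hexan-3-yl]oxy}-N,N-dimethylacetamide | CN(C)C(=O)CO[C@H](CC)[C@H](OCOC)CCO | intermediate
10 | 2-{[(3R,4R)-4-(methoxymethoxy)-6-oxohexan-3-yl]oxy}-N,N-dimethylacetamide | CN(C)C(=O)CO[C@H](CC)[C@H](OCOC)CC=O | intermediate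
11 | dimethyl (1-diazo-2-oxopropyl)phosphonate | COP(=O)(OC)C(=[N+]=[N-])C(C)=O | starting material
12 | 2-{[(3R,4R)-4-(methoxymethoxy)hept-6-yn-3-yl]oxy}-N,N-dimethylacetamide | CN(C)C(=O)CO[C@H](CC)[C@H](OCOC)CC#C | intermediate
13 | iodine monochloride | ClI | starting material
14 | 2-{[(3R,4R,6E)-6-chloro-7-iodo-4-(methoxymethoxy)hept-6-en-3-yl]oxy}-N,N-dimethylacetamide | CN(C)C(=O)CO[C@H](CC)[C@H](OCOC)C/C(Cl)=C\I | intermediate
15 | carbon monoxide | [C-]#[O+] | starting material
16 | methyl (2E,5R,6R)-3-chloro-6-[2-(dimethylamino)-2-oxoethoxy]-5-(methoxymethoxy)oct-2-enoate | CN(C)C(=O)CO[C@H](CC)[C@H](OCOC)C/C(Cl)=C\C(=O)OC | intermediate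
17 | 2-{[(3R,4R,6E)-6-chloro-8-hydroxy-4-(methoxymethoxy)oct-6-en-3-yl]oxy}-N,N-dimethylacetamide | CN(C)C(=O)CO[C@H](CC)[C@H](OCOC)C/C(Cl)=C\CO | intermediate
18 | allylic methanesulfonate of 17 | CN(C)C(=O)CO[C@H](CC)[C@H](OCOC)C/C(Cl)=C\COS(C)(=O)=O | intermediate (not isolated)
19 | 2-{[(3R,4R,6E)-6,8-dichloro-4-(methoxymethoxy)oct-6-en-3-yl]oxy}-N,N-dimethylacetamide | CN(C)C(=O)CO[C@H](CC)[C@H](OCOC)C/C(Cl)=C\CCl | intermediate
20 | potassium (Z)-amide enolate of 19 | CN(C)/C([O-])=C/O[C@H](CC)[C@H](OCOC)C/C(Cl)=C\CCl.[K+] | intermediate (not isolated)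
21 | (2R,4E,7R,8R)-5-chloro-8-ethyl-7-(methoxymethoxy)-N,N-dimethyl-3,6,7,8-tetrahydro-2H-oxocine-2-carboxamide | CN(C)C(=O)[C@H]1C/C=C(/Cl)C[C@@H](OCOC)[C@@H](CC)O1 | intermediate
22 | (2R,4E,7R,8R)-5-chloro-8-ethyl-7-hydroxy-N,N-dimethyl-3,6,7,8-tetrahydro-2H-oxocine-2-carboxamide | CN(C)C(=O)[C@H]1C/C=C(/Cl)C[C@@H](O)[C@@H](CC)O1 | intermediate
23 | carbon tetrabromide | BrC(Br)(Br)Br | starting material
24 | (2R,4E,7S,8R)-7-bromo-5-chloro-8-ethyl-N,N-dimethyl-3,6,7,8-tetrahydro-2H-oxocine-2-carboxamide | CN(C)C(=O)[C@H]1C/C=C(/Cl)C[C@H](Br)[C@@H](CC)O1 | intermediate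
25 | (2R,4E,7S,8R)-7-bromo-5-chloro-8-ethyl-3,6,7,8-tetrahydro-2H-oxocine-2-carbaldehyde | O=C[C@H]1C/C=C(/Cl)C[C@H](Br)[C@@H](CC)O1 | intermediate
26 | allyl chloride | C=CCCl | starting material
27 | (Z)-γ-chloroallyl-diisopinocampheylborane [Ipc from (−)-α-pinene] | Cl/C=C\CB([C@H]1C[C@H]2C[C@@H]([C@@H]1C)C2(C)C)[C@H]1C[C@H]2C[C@@H]([C@@H]1C)C2(C)C | intermediate (not isolated)
28 | (1S,2S)-1-[(2R,4E,7S,8R)-7-bromo-5-chloro-8-ethyl-3,6,7,8-tetrahydro-2H-oxocin-2-yl]-2-chlorobut-3-en-1-ol | C=C[C@H](Cl)[C@@H](O)[C@H]1C/C=C(/Cl)C[C@H](Br)[C@@H](CC)O1 | intermediate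
29 | (triisopropylsilyl)acetylene | C#C[Si](C(C)C)(C(C)C)C(C)C | starting material
30 | vinyl bromide | C=CBr | starting material
31 | triisopropyl(but-3-en-1-yn-1-yl)silane | C=CC#C[Si](C(C)C)(C(C)C)C(C)C | intermediate
32 | (1S,2S,3Z)-1-[(2R,4E,7S,8R)-7-bromo-5-chloro-8-ethyl-3,6,7,8-tetrahydro-2H-oxocin-2-yl]-2-chloro-6-(triisopropylsilyl)hex-3-en-5-yn-1-ol | CC(C)[Si](C#C/C=C\[C@H](Cl)[C@@H](O)[C@H]1C/C=C(/Cl)C[C@H](Br)[C@@H](CC)O1)(C(C)C)C(C)C | intermediate
33 | (1S,2S,3Z)-1-[(2R,4E,7S,8R)-7-bromo-5-chloro-8-ethyl-3,6,7,8-tetrahydro-2H-oxocin-2-yl]-2-chlorohex-3-en-5-yn-1-ol | C#C/C=C\[C@H](Cl)[C@@H](O)[C@H]1C/C=C(/Cl)C[C@H](Br)[C@@H](CC)O1 | target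

**Step count**

Total steps: 17. Longest linear sequence: 16 (steps 1–14, 16 and 17; step 15 prepares the enyne partner).

**Steps most likely to fail**

Step 14. The reagent has to override the aldehyde's own facial preference (mismatched double stereodifferentiation), and the α-alkoxy aldehyde may epimerise at C7 before it is trapped. The fallback sets out from 25 and replaces boron-allyl transfer by an auxiliary-controlled aldol. An Evans syn-aldol with the dibutylboron enolate of (R)-4-benzyl-3-(chloroacetyl)oxazolidin-2-one (Bu2BOTf, iPr2NEt, CH2Cl2, −78 °C) should give the syn α-chloro-β-hydroxy imide F1. Silylation (TBSOTf, 2,6-lutidine) would give the silyl ether F2, and LiBH4 would cleave the auxiliary reductively to the primary alcohol F3. Dess–Martin oxidation would give the α-chloro aldehyde F4, and Wittig methylenation (Ph3P=CH2, THF, −78 °C) the protected chlorohydrin F5. HF·pyridine in THF would then remove the silyl group and return to 28, after which steps 16 and 17 follow unchanged.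

Step 16. The Z/E selectivity may be poor, or turnover slow, on an alkene flanked by a secondary chloride. The fallback sets out from 28 and builds the Z-enyne by carbonyl olefination instead of metathesis. Silylation (Et3SiCl, imidazole) would give the triethylsilyl ether F6. Ozonolysis of the terminal alkene (O3, CH2Cl2, −78 °C; PPh3), which should be faster than attack on the electron-poor ring chloroalkene, would give the α-chloro aldehyde F7. Peterson olefination with lithiated 1,3-bis(triisopropylsilyl)propyne (n-BuLi, THF, −78 °C → rt), which is Z-selective for steric reasons, would give the bis-silylated enyne F8. Bu4NF buffered with AcOH would remove both silyl groups and come back to the route at the target 33.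

Step 12. Inversion may be lost through participation of the ring oxygen, or the activated alcohol may undergo E2 elimination under the hot one-pot conditions. The fallback sets out from 22 and separates activation from displacement. ClCH2SO2Cl with 2,6-lutidine in CH2Cl2 at 0 °C would give the isolable chloromethanesulfonate F9. SN2 displacement with Bu4NBr in toluene at about 50 °C should then deliver the inverted bromide and come back to the route at 24.

**Further compounds**

F1 | step 14 | (R)-4-benzyl-3-{(2R,3S)-3-[(2R,4E,7S,8R)-7-bromo-5-chloro-8-ethyl-3,6,7,8-tetrahydro-2H-oxocin-2-yl]-2-chloro-3-hydroxypropanoyl}oxazolidin-2-one | O=C1OC[C@@H](Cc2ccccc2)N1C(=O)[C@H](Cl)[C@@H](O)[C@H]1C/C=C(/Cl)C[C@H](Br)[C@@H](CC)O1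
F2 | step 14 | tert-butyldimethylsilyl ether of F1 | O=C1OC[C@@H](Cc2ccccc2)N1C(=O)[C@H](Cl)[C@@H](O[Si](C)(C)C(C)(C)C)[C@H]1C/C=C(/Cl)C[C@H](Br)[C@@H](CC)O1
F3 | step 14 | (2S,3S)-3-[(2R,4E,7S,8R)-7-bromo-5-chloro-8-ethyl-3,6,7,8-tetrahydro-2H-oxocin-2-yl]-3-(tert-butyldimethylsilyloxy)-2-chloropropan-1-ol | OC[C@H](Cl)[C@@H](O[Si](C)(C)C(C)(C)C)[C@H]1C/C=C(/Cl)C[C@H](Br)[C@@H](CC)O1
F4 | step 14 | (2R,3S)-3-[(2R,4E,7S,8R)-7-bromo-5-chloro-8-ethyl-3,6,7,8-tetrahydro-2H-oxocin-2-yl]-3-(tert-butyldimethylsilyloxy)-2-chloropropanal | O=C[C@H](Cl)[C@@H](O[Si](C)(C)C(C)(C)C)[C@H]1C/C=C(/Cl)C[C@H](Br)[C@@H](CC)O1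
F5 | step 14 | tert-butyldimethylsilyl ether of 28 | C=C[C@H](Cl)[C@@H](O[Si](C)(C)C(C)(C)C)[C@H]1C/C=C(/Cl)C[C@H](Br)[C@@H](CC)O1
F6 | step 16 | triethylsilyl ether of 28 | C=C[C@H](Cl)[C@@H](O[Si](CC)(CC)CC)[C@H]1C/C=C(/Cl)C[C@H](Br)[C@@H](CC)O1
F7 | step 16 | (2R,3S)-3-[(2R,4E,7S,8R)-7-bromo-5-chloro-8-ethyl-3,6,7,8-tetrahydro-2H-oxocin-2-yl]-2-chloro-3-(triethylsilyloxy)propanal | O=C[C@H](Cl)[C@@H](O[Si](CC)(CC)CC)[C@H]1C/C=C(/Cl)C[C@H](Br)[C@@H](CC)O1
F8 | step 16 | triethylsilyl ether of 32 | CC(C)[Si](C#C/C=C\[C@H](Cl)[C@@H](O[Si](CC)(CC)CC)[C@H]1C/C=C(/Cl)C[C@H](Br)[C@@H](CC)O1)(C(C)C)C(C)C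
F9 | step 12 | (2R,4E,7R,8R)-5-chloro-2-(dimethylcarbamoyl)-8-ethyl-3,6,7,8-tetrahydro-2H-oxocin-7-yl chloromethanesulfonate | CN(C)C(=O)[C@H]1C/C=C(/Cl)C[C@@H](OS(=O)(=O)CCl)[C@@H](CC)O1
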